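The rate constants are invented; no experiment stands behind them.

The ratio to watch is the rate at which starting material pairs off into homo dimer over the rate at which the catalyst turns it into target, and that ratio moves as the starting material is used.

in all of them: starting material 0.20 M; second substrate 1.00 equiv; free catalyst 0.063 mol%; impurity 23 µM; time 1.5 min

|  | temperature |
|---|---|
| winter | −20 °C |
| noon | 20 °C |
| autumn | 0 °C |

    starting material + free catalyst ⇌ catalyst intermediate A (K1 = 169 M⁻¹, k1 = 5950 M⁻¹ s⁻¹, Ea1 = 28.0 kJ mol⁻¹, ΔH1 = −15.0 kJ mol⁻¹)
    catalyst intermediate A → free catalyst + target (k2 = 51.2 s⁻¹, Ea2 = 65.0 kJ mol⁻¹)
    second substrate + free catalyst ⇌ catalyst intermediate B (K3 = 29.0 M⁻¹, k3 = 26100 M⁻¹ s⁻¹, Ea3 = 28.0 kJ mol⁻¹, ΔH3 = −52.0 kJ mol⁻¹)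
    catalyst intermediate B → free catalyst + second product (k4 = 391 s⁻¹, Ea4 = 64.0 kJ mol⁻¹)
    2 starting material → homo dimer (k5 = 0.999 M⁻¹ s⁻¹, Ea5 = 47.0 kJ mol⁻¹)
    free catalyst + impurity → spent catalyst (k6 = 3.80 × 10⁵ M⁻¹ s⁻¹, Ea6 = 20.0 kJ mol⁻¹)
    (constants at 20 °C)

- in percentages every species weighs as the starting material in it: one homo dimer counts as two
- where a step has two of a species, its rate is k times that concentration squared, and two are used at each turn
- all constants are for 20 °C and move with temperature by the activation energies and enthalpies

- the flask with the highest amount of target, in percent of the starting material charged ("all alike" if they lie within 1.5 percentage points) (winter / noon / autumn / all alike)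
- final target, as a percentage of the starting material charged, in winter
- final target, as a percentage of the starting material charged, in noon
- final target, as a percentage of the starting material charged, in autumn

My own reckoning is a ledger of the starting material at noon. The charge holds 126 µM of free catalyst, and each impurity takes one away, which leaves 103 µM working. If all of that sat as catalyst intermediate A, target would form at 51.2 s⁻¹ times this, or 5.27 mM s⁻¹. The homo dimer step removes starting material at twice 0.999 M⁻¹ s⁻¹ times [starting material] squared, which at the start is 79.9 mM s⁻¹, far faster.

The two rates are equal at the crossover concentration, the [starting material] at which dimer loss equals full catalyst turnover: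

[starting material] at crossover = 0.0514 M

With all working catalyst counted as catalyst intermediate A, the share of starting material going to target at any moment is one over one plus the square of [starting material] over the crossover. So the ledger is kept by the fraction left. Taking the charge in 4 equal slices, each entered at its middle concentration:

at 0.175 M: 7.93% to target
at 0.125 M: 14.5% to target
at 0.0750 M: 31.9% to target
at 0.0250 M: 80.9% to target

On this reckoning the noon books close at 33.8% target and 66.2% homo dimer. Catalyst held as catalyst intermediate B makes no target, and the ledger counts all working catalyst as catalyst intermediate A, so the noon flask should come in under this entry.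

Going from noon to winter slows the step from catalyst intermediate A to target by a factor of 68 and the homo dimer step by 21, so with the same working catalyst the winter crossover comes out at 0.0287 M, lower than at noon. In winter the clock also counts: all working catalyst sitting as catalyst intermediate A for 1.5 min gives target amounting to 3.51% of the charge. Noon should therefore lead, its entry being larger than this winter one, and autumn, between the two in temperature, is placed between them without a figure of mine.

The forecast names noon, with 1.3% in winter, 26% at noon and 16.3% in autumn; its noon figure stands below my noon ledger. Its grounds: "The second substrate competes for the catalyst and holds it, so the target forms at a low rate until that substrate is used up."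

The simulation gives 1.26% in winter, 26.2% at noon and 16.3% in autumn, so noon stands highest and the forecast is right on each answer. The noon flask ends with 0% starting material and 73.8% homo dimer.

The main loss of target at noon is the passing of starting material into homo dimer: with that step struck out, target reaches 100% instead of 26.2%. The noon ledger's 33.8% stands above the reading of 26.2%. In the neighbouring flask, noon with 0.16 mol% of free catalyst, the crossover rises to 0.0872 M, the ledger gives 50.6%, and the flask gives 43.1%.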